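**Strategy.** With the arene numbered C1 (alkenyl), C3 (OH), C4 (methyl) and C6 (isobutyrate), the acyl carbon on O6 and the side-chain carbon Cα on neighbouring C1 are read as the two carbons of a furan C=C bond fused across C1–C6 (a benzofuran ring). Ozonolysis of a 2-isopropyl-3-(benzoyloxymethyl)benzofuran then releases the aryl ester and the aryl ketone together. The benzofuran should arise in one operation from 2-methyl-1,4-benzoquinone and ethyl 4-methyl-3-oxopentanoate: a ZnCl2-promoted conjugate addition/cyclodehydration forges C1–Cα and O6–C(isopropyl), closes the furan and leaves the C3 hydroxyl free. Since quinone and keto ester can both be purchased, the annulation is the opening step.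

Key step: step 1

Remark: the target has no stereocentre, so none has to be set; the sp3 centres of the transient compounds 3, 4 and 10 are racemic and are erased.

**Step 1**
Reactants: 1 2-methyl-1,4-benzoquinone; 2 ethyl 4-methyl-3-oxopentanoate
Product: 5 ethyl 5-hydroxy-2-isopropyl-6-methylbenzofuran-3-carboxylate, via hydroquinone Michael adduct 3 (not isolated), via cyclic hemiketal 4 (not isolated)
Conditions: ZnCl2 (1 equiv), 2 (1.5 equiv), EtOH, reflux; 1 added in portions
Reagents that add atoms: none
Why: ZnCl2 chelates keto ester 2 as its zinc enolate and activates quinone 1, so the enol carbon adds in Michael fashion to the quinone CH para to the methyl-bearing carbon (C1–Cα bond) and the adduct tautomerises to hydroquinone 3. The hydroxyl next to the new substituent (future O6) then attacks the isobutyryl ketone in a 5-exo-trig closure to hemiketal 4, and loss of water aromatises the new ring to the furan (O6–C(isopropyl) bond). The closest known reaction type is the Lewis-acid-mediated condensation of 1,4-benzoquinones with β-keto esters to 5-hydroxybenzofuran-3-carboxylates, the oxygen counterpart of the Nenitzescu indole synthesis. No stereocentre is created, since the sp3 centres of 3 and 4 vanish on aromatisation. The step needs attack at that one CH, which the substrate secures because the methyl group makes its own double bond the poorer acceptor and, by vinylogous donation, deactivates the far carbonyl to which the other free CH of the unsubstituted double bond is the β-position, whereas the attacked CH is β to the undiminished carbonyl beside the methyl-bearing carbon. The sequence is redox-neutral and leaves the other hydroxyl (future C3–OH, beside the methyl group) free, and portionwise addition of 1 limits oxidation of 3 by unreacted quinone.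

**Step 2**
Reactants: 5 ethyl 5-hydroxy-2-isopropyl-6-methylbenzofuran-3-carboxylate
Product: 6 ethyl 5-(tert-butyldimethylsilyloxy)-2-isopropyl-6-methylbenzofuran-3-carboxylate
Conditions: TBSCl, imidazole, DMF, rt
Reagents that add atoms: tert-butyldimethylsilyl chloride, CC(C)(C)[Si](C)(C)Cl
Why: Imidazole-promoted O-silylation of the only hydroxyl should mask the phenol as an aryl silyl ether that tolerates hydride, acylation, ozone and the methylenation reagent.

**Step 3**
Reactants: 6 ethyl 5-(tert-butyldimethylsilyloxy)-2-isopropyl-6-methylbenzofuran-3-carboxylate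
Product: 7 [5-(tert-butyldimethylsilyloxy)-2-isopropyl-6-methylbenzofuran-3-yl]methanol
Conditions: iBu2AlH (3 equiv), CH2Cl2, −78 → 0 °C; aq. potassium sodium tartrate (KNaC4H4O6)
Reagents that add atoms: none
Why: Hydride reduction of an ester to the primary alcohol with iBu2AlH should leave the furan and the aryl silyl ether untouched at low temperature, and the neutral tartrate work-up spares the acid-sensitive furylmethyl alcohol.

**Step 4**
Reactants: 7 [5-(tert-butyldimethylsilyloxy)-2-isopropyl-6-methylbenzofuran-3-yl]methanol; 8 benzoyl chloride
Product: 9 [5-(tert-butyldimethylsilyloxy)-2-isopropyl-6-methylbenzofuran-3-yl]methyl benzoate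
Conditions: BzCl, Et3N, DMAP (cat.), CH2Cl2, 0 °C
Reagents that add atoms: benzoyl chloride (compound 8), O=C(Cl)c1ccccc1
Why: DMAP-catalysed acylation of a primary alcohol with an acid chloride should be clean because the phenol is silylated and no other nucleophilic site remains.

**Step 5**
Reactants: 9 [5-(tert-butyldimethylsilyloxy)-2-isopropyl-6-methylbenzofuran-3-yl]methyl benzoate
Product: 11 2-[5-(tert-butyldimethylsilyloxy)-2-(isobutyryloxy)-4-methylphenyl]-2-oxoethyl benzoate, via bicyclic ozonide 10 (not isolated)
Conditions: O3, CH2Cl2, −78 °C (Sudan Red 7B end point); then PPh3, −78 °C → rt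
Reagents that add atoms: ozone, [O-][O+]=O
Why: Ozonolysis of the enol-ether-like C2=C3 bond of a 2,3-disubstituted benzofuran (Criegee cleavage, then reduction of the ozonide) is a known route to 2-acyloxyaryl ketones and should turn furan C2 into the isobutyrate carbonyl on O6 and furan C3 into the ketone at Cα, with methanol left out so that no tetrahedral intermediate can expel the phenol and the dye end point sparing the silyloxyarene.

**Step 6**
Reactants: 11 2-[5-(tert-butyldimethylsilyloxy)-2-(isobutyryloxy)-4-methylphenyl]-2-oxoethyl benzoate
Product: 12 2-[5-(tert-butyldimethylsilyloxy)-2-(isobutyryloxy)-4-methylphenyl]prop-2-en-1-yl benzoate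
Conditions: Zn, CH2Br2, TiCl4, THF, −40 → 5 °C (reagent aged); then 11, CH2Cl2, 0 °C → rt; aq. NaHCO3
Reagents that add atoms: dibromomethane, BrCBr
Why: Takai–Lombardo methylenation with the geminal dizinc/titanium reagent is non-basic and selective for ketones over esters, so it should avoid the enolisation, Baker–Venkataraman acyl transfer and ester attack that a phosphorus ylide would invite.

**Step 7**
Reactants: 12 2-[5-(tert-butyldimethylsilyloxy)-2-(isobutyryloxy)-4-methylphenyl]prop-2-en-1-yl benzoate
Product: 13 2-[5-hydroxy-2-(isobutyryloxy)-4-methylphenyl]prop-2-en-1-yl benzoate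
Conditions: HF·pyridine, pyridine, THF, 0 °C → rt
Reagents that add atoms: none
Why: Fluoride-mediated cleavage of an aryl silyl ether under buffered, weakly acidic conditions should free the C3 phenol without touching the aryl isobutyrate or the allylic benzoate, which a basic fluoride source could cleave.

**Compound list**
1 | 2-methyl-1,4-benzoquinone | CC1=CC(=O)C=CC1=O | starting material
2 | ethyl 4-methyl-3-oxopentanoate | CCOC(=O)CC(=O)C(C)C | starting material
3 | ethyl 2-(2,5-dihydroxy-4-methylphenyl)-4-methyl-3-oxopentanoate (hydroquinone Michael adduct, racemic) | CCOC(=O)C(C(=O)C(C)C)c1cc(O)c(C)cc1O | intermediate (not isolated)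
4 | ethyl 2,5-dihydroxy-2-isopropyl-6-methyl-2,3-dihydrobenzofuran-3-carboxylate (cyclic hemiketal, racemic mixture of diastereomers) | CCOC(=O)C1c2cc(O)c(C)cc2OC1(O)C(C)C | intermediate (not isolated)
5 | ethyl 5-hydroxy-2-isopropyl-6-methylbenzofuran-3-carboxylate | CCOC(=O)c1c(C(C)C)oc2cc(C)c(O)cc12 | intermediate
6 | ethyl 5-(tert-butyldimethylsilyloxy)-2-isopropyl-6-methylbenzofuran-3-carboxylate | CCOC(=O)c1c(C(C)C)oc2cc(C)c(O[Si](C)(C)C(C)(C)C)cc12 | intermediate
7 | [5-(tert-butyldimethylsilyloxy)-2-isopropyl-6-methylbenzofuran-3-yl]methanol | OCc1c(C(C)C)oc2cc(C)c(O[Si](C)(C)C(C)(C)C)cc12 | intermediate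
8 | benzoyl chloride | O=C(Cl)c1ccccc1 | starting material
9 | [5-(tert-butyldimethylsilyloxy)-2-isopropyl-6-methylbenzofuran-3-yl]methyl benzoate | O=C(OCc1c(C(C)C)oc2cc(C)c(O[Si](C)(C)C(C)(C)C)cc12)c1ccccc1 | intermediate
10 | bicyclic ozonide: 1,2,4-trioxolane bridging the former furan C2 and C3 (racemic; bridgehead configurations fixed by the bicycle) | CC(C)C12OOC(COC(=O)c3ccccc3)(O1)c1cc(O[Si](C)(C)C(C)(C)C)c(C)cc1O2 | intermediate (not isolated)
11 | 2-[5-(tert-butyldimethylsilyloxy)-2-(isobutyryloxy)-4-methylphenyl]-2-oxoethyl benzoate | CC(C)C(=O)Oc1cc(C)c(O[Si](C)(C)C(C)(C)C)cc1C(=O)COC(=O)c1ccccc1 | intermediate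
12 | 2-[5-(tert-butyldimethylsilyloxy)-2-(isobutyryloxy)-4-methylphenyl]prop-2-en-1-yl benzoate | C=C(COC(=O)c1ccccc1)c1cc(O[Si](C)(C)C(C)(C)C)c(C)cc1OC(=O)C(C)C | intermediate
13 | 2-[5-hydroxy-2-(isobutyryloxy)-4-methylphenyl]prop-2-en-1-yl benzoate | C=C(COC(=O)c1ccccc1)c1cc(O)c(C)cc1OC(=O)C(C)C | target

**Total step count:** 7
**Longest linear sequence:** 7 steps (1 and 2 to 13)

**Steps most likely to fail**

Step 1. The adduct hydroquinone may be oxidised by unreacted quinone, which leads to over-addition and tar. The conjugate addition may also stray to the other free CH, and closure onto the hindered isopropyl ketone may lose out to lactonisation onto the ester. Fallback: the route would set out from 2 together with 2-methylhydroquinone F1 in place of 1. PhI(OAc)2 with ZnI2 in chlorobenzene at about 95 °C would run an oxidative coupling in which the quinone is generated a little at a time and trapped by the zinc enolate as it forms, so that little free quinone is present to oxidise the adduct. Cyclodehydration under the same Lewis acid should follow, and the fallback comes back to the route at 5.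

Step 5. Excess ozone may attack the electron-rich silyloxy-substituted benzene ring, and the ozonide may ionise or rearrange instead of being reduced cleanly. Fallback: setting out from 9, OsO4 (cat.) with N-methylmorpholine N-oxide in acetone/water should dihydroxylate the furan C2=C3 bond from one face to give the racemic cis-2,3-diol F2, a cyclic hemiketal diol. Pb(OAc)4 in anhydrous CH2Cl2 at 0 °C should then cleave the glycol C–C bond; the cleavage must be fast and anhydrous so that the ring-closed form reacts before it opens to a hydroxy ketone. The fallback comes back to the route at 11.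

Step 6. Zinc or low-valent titanium may reductively remove the α-benzoyloxy group, and the hindered ortho-substituted aryl ketone may convert sluggishly. Fallback: setting out from 11, Me3SiCH2MgCl pre-complexed with anhydrous CeCl3 in THF at −78 °C should add to the ketone faster than to the two esters, since the organocerium is nucleophilic but weakly basic. A cold AcOH quench, which forestalls acyl transfer to the tertiary alkoxide, should give the racemic β-hydroxysilane F3. Catalytic TsOH in CH2Cl2 at 0 °C should then trigger the acid-type Peterson elimination, and the fallback comes back to the route at 12.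

**Further compounds**
F1 | step 1 | 2-methylhydroquinone (2-methylbenzene-1,4-diol) | Cc1cc(O)ccc1O
F2 | step 5 | [5-(tert-butyldimethylsilyloxy)-2,3-dihydroxy-2-isopropyl-6-methyl-2,3-dihydrobenzofuran-3-yl]methyl benzoate (cis-diol, racemic, one enantiomer drawn) | CC(C)[C@]1(O)Oc2cc(C)c(O[Si](C)(C)C(C)(C)C)cc2[C@]1(O)COC(=O)c1ccccc1
F3 | step 6 | 2-[5-(tert-butyldimethylsilyloxy)-2-(isobutyryloxy)-4-methylphenyl]-2-hydroxy-3-(trimethylsilyl)propyl benzoate (racemic) | CC(C)C(=O)Oc1cc(C)c(O[Si](C)(C)C(C)(C)C)cc1C(O)(C[Si](C)(C)C)COC(=O)c1ccccc1
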